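All runs stem from a simulated flask from invented constants; scatter was added.

Per minute, what share of the E present turns into L? The reckoning below hangs on that question, so watch the early readings.

| setting | midnight | dusk | summer | violet | green |
|---|---|---|---|---|---|
| E | 1 M | 1.4 M | 2.2 M | 1.0 M | 1.0 M |
| remark | run made earlier | run made earlier | run made earlier | everything together in a closed stirred flask, run for 1.5 h | a single well-mixed tank run continuously and read at steady state, 1.5 h in it on average |
| time |  |  |  | 1.5 h |  |

| run | time / min | L / % |
|---|---|---|
| midnight | 6.00 | 13.9 |
| midnight | 20.0 | 37.2 |
| midnight | 40.0 | 55.8 |
| midnight | 50.0 | 61.5 |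
| dusk | 8.00 | 18.3 |
| dusk | 20.0 | 36.4 |
| dusk | 50.0 | 57.1 |
| dusk | 120 | 71.8 |
| summer | 8.00 | 17.6 |
| summer | 20.0 | 34.3 |
| summer | 50.0 | 51.7 |
| summer | 120 | 62.7 |

(scatter of a reading: 0.3 percentage points)

- the stated concentrations are those of everything mixed, before any reaction; amounts are the same in each set-up
- the earlier runs were made in a closed, stirred flask

1. the set-up with the highest amount of L at the outlet or at the end, in percent of the E put in ("none" if the first two lie within 2 percentage points) (violet / green / none)
2. amount of L at the outlet or at the end, in percent of the E put in, violet
3. amount of L at the outlet or at the end, in percent of the E put in, green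

What does the earliest midnight reading give? It shows 13.9 % of L after 6.00 min, which, taken as first order, is 0.0249 /min.

Does the charge change that? Read the same way, the first dusk reading gives 0.0253 /min and the first summer reading 0.0242 /min.

What do you carry to the new vessels? The lifetimes E spends there, this constant times 1.5 h, which is 2.24 (the Damköhler number); for the green tank that time is an average.

And the closed forms? Integrating this first-order rate, my estimate has E falling exponentially in the violet flask, with 10.6 % left at the end. For the green tank, with feed balancing outflow plus reaction, the same estimate keeps one part in one plus the lifetimes, 30.8 %.

But the dusk run after 120 min has had 2.99 lifetimes and reads 71.8 % of L, with the summer run lower at 62.7 %. Doesn't that sink the count? It sinks it as a figure for L, so I commit to E left and to the order: my reckoning puts violet ahead, since on this estimate violet leaves less E than green, by 20 percentage points.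

The forecast also says violet, with 72.5 % for violet and 63.5 % for green, on the grounds that “The tank holds E low, which favours the first-order path, but the unfinished conversion costs more”.

The flask gives 73.1 % of L in violet and 56.2 % in green, so violet leads and the forecast's green stands 7.3 points too high.

    G → J (k = 5.60 × 10⁻⁴ /s)
    E + L → X (k = 5.00 × 10⁻⁵ /M/s)
    E ⇌ L + G (K = 1.20 M, k = 4.30 × 10⁻⁴ /s)

The green tank holds E at 0.336 M everywhere, and violet ends with 17.1 % of its charged E. Put through the closed forms, the carried lifetimes give 10.6 % of E left for violet against that 17.1 %, and 30.8 % for green against the 33.6 % at its outlet.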